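# Proposal: anodic closure of ring A in a synthesis of CNP0215744.1

Eremophilane numbering is used throughout. Ring A is C1, C2, C3, C4, C5, C10. Ring B is C5, C6, C7, C8, C9, C10. C11–C13 form the isopropylidene, C14 is the methyl on C5 and C15 the methyl on C4. Primed locants refer to the acyl chain.

## The problem

The target is a bicyclic sesquiterpenoid ester. Two six-membered rings share the C5–C10 bond; ring A carries the C1=C2 alkene, the acylated C3 oxygen and the C4 methyl, and ring B carries the quaternary C5 methyl, the C7 isopropylidene, the C8 ketone and the C9=C10 alkene. Three contiguous ring stereocentres (3S, 4R, 5R) hold the oxygen and both methyl groups on one face. The fourth, C6′ (S) in the dienoate, is too remote to be induced and must be bought.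

C5 is quaternary and can only be set by a C–C bond-forming event. C4 has to be set with it, because C4 becomes epimerisable once C3 is a ketone and no clear thermodynamic bias is expected there. C3 can be set last, since the axial C5 methyl shields one face of a C3 carbonyl.

The cross-conjugated trienone, the allylic C3 ester and the dienoate with its α-branched terminus will not tolerate strong base, strong acid or non-selective hydride. The acyl group therefore has to arrive at the end.

The enabling feature is the dissonant 1,6 relation between the C3 oxygen and the C8 ketone through C2, C1, C10 and C9. C2 is the α-carbon of a C3 ketone and C1 is the vinylogous γ-carbon of the C8 enone, so both are donors. In the open form they are the two CH2 termini of a hexa-1,5-diene held together by the C4–C5 bond, and only an oxidative union can join them.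

## Retrosynthesis

**C3–O acyl bond.** Target 27 is cut into alcohol 20 and (2E,4E,6S)-6-methylocta-2,4-dienoic acid 25. The cut comes last so that the dienoate and its C6′ stereocentre never meet enolate chemistry; acylating earlier would expose that centre to the amide base needed at C7. The forward step must acylate a hindered axial allylic alcohol without isomerising the diene, which is asked of a mixed anhydride 26.

**C4′=C5′ of the acid.** Acid 25 comes from ester 24, made by olefination of (2S)-2-methylbutanal 23 with phosphonate 22. Aldehyde 23 comes from commercial (2S)-2-methylbutan-1-ol 21. This puts the stereocentre in a purchased C5 unit and forms both alkenes in one operation. The aldehyde must be used without racemisation.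

**C7–C11 bond and the C3 protecting group.** Alcohol 20 is traced through silyl ether 19 and mesylate 18 to aldol adduct 17, and from there to dienone 15 and acetone 16. In 15 the only enolisable α-position of the C8 ketone is C7, so kinetic deprotonation is unambiguous. Installing the isopropylidene earlier would add γ-hydrogens that compete in every later enolisation.

**C1=C2 alkene and the C3 stereocentre.** Dienone 15 comes from enone 14 by γ,δ-dehydrogenation. Silyl ether 14 comes from alcohol 13, and 13 from dione 12 by reduction. A ketone at C3 is exactly what the ring-closing step leaves behind, and it is the best handle for the last stereocentre. The forward reduction must select the saturated C3 ketone over the C8 enone and deliver hydride anti to C14.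

**C1–C2 bond (key step).** Dione 12 is opened to bis(silyl enol ether) 11. Polar alternatives fail because both carbons are donors. The neighbouring cut at C5–C10 or C4–C5 would return to annulation chemistry that builds the quaternary centre and ring A together. Precursor 11 is monocyclic, carries C4 and C5 already, and has one ring and no stereocentre less than 12. The forward step must oxidise the dienol ether selectively, bond C1 to C2 and leave C4 untouched.

**C2 methylene and the two O–Si bonds.** Precursor 11 is derived from silyl ester 10 by carbonyl methylenation, which supplies C2 and the C2=C3 enol ether in one step. Ester 10 comes from enone acid 8 through dianion 9. Generating both enol ethers by deprotonation was set aside for two reasons. The ring terminus needs equilibrating conditions to reach the extended C1 dienolate instead of the kinetic C7 enolate, and under those conditions a C3 ketone would epimerise C4. A carboxylate at C3 is inert, keeps C4–H non-acidic, and is later converted directly into the silyl enol ether.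

**C8 oxygen.** Enone acid 8 comes from acid 7 by allylic oxidation. C8 is the only ring methylene next to the C9=C10 alkene and C5 is blocked, so the position is defined by the substrate.

**C4–C5 bond.** Acid 7 is cut between C4 and C5 by an ester-enolate [3,3] shift of propanoate 4, through ketene acetal 5 and silyl ester 6. Propanoate 4 comes from alcohol 2 and propanoyl chloride 3, and 2 from commercial enone 1. One reagent-controlled carbinol centre is thereby turned into the quaternary C5 and, through the ketene acetal geometry, the C4 centre. The forward step needs complete chirality transfer and a single transition-state topology.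

## Roads not taken

**Alternative 1:** The angular methyl is disconnected as a cyclopropane (bonds C5–C14 and C10–C14). Forward, Et2Zn and CH2I2 would be held by the C3 alkoxide of the Birch-derived homoallylic alcohol A1 and transfer CH2 to the tetrasubstituted C5=C10 alkene, giving A2 with the bridge on the hydroxyl face. Later ketal removal and opening of the three-membered ring toward C9 would reveal C14 and the enone.

- Merits: every operation is established, the ring system comes from a cheap arene, and the cis relation between the C3 oxygen and C14 is guaranteed by directed delivery.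
- Weak points: C3 and C4 must first be set in absolute and relative terms on a flexible Birch product; the alkene is tetrasubstituted and the directing group only homoallylic; C1=C2 and the isopropylidene still have to be added as in the chosen plan.
- Comparison: this road is safer in that it needs no untested reaction. The chosen plan offers a shorter skeletal sequence in which one bond closes ring A and leaves both carbonyl groups at the right oxidation level, with C4 and C5 fixed by chirality transfer before the ring exists.

**Alternative 2:** The cut opens C3–C4 and C5–C10 together. Forward, a diene unit C10=C1–C2=C3, whose C10 is the central carbon of an axially chiral allene and whose C3 bears a silyloxy group, would add on heating to a tethered trisubstituted C4=C5 alkene and give A3 in one step.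

- Merits: it is the most convergent of the four plans. Both rings, both ring alkenes, the C3 oxygen and all three ring stereocentres appear at once.
- Weak points: the allene must be made as one enantiomer; its axis, the endo/exo preference and the alkene geometry must all line up in a single transition state; the dienophile is unactivated; C8 arrives as a methylene, so a late allylic oxidation has to choose C8 over the other allylic positions of a diene that also carries the C3 ether.
- Comparison: in bond economy this road is better than the chosen one. The chosen plan decouples stereocontrol into steps that can be corrected one at a time and has the C8 oxygen in place from the start.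

**Alternative 3:** The cut is C1–C10. Zerovalent palladium generated from Pd(OAc)2 and a phosphine would insert into the C1–I bond of the prochiral cyclohexadienone A4. The alkenylpalladium would add 6-exo to one of the two ring alkenes, and β-hydride loss would give A5.

- Merits: only established palladium chemistry is used, C1=C2 is present without a dehydrogenation step, and the remaining C6=C7 enone could carry the isopropylidene in by reductive aldol chemistry. In endgame length this road is as good as or better than the chosen one.
- Weak points: the C4 and C3 centres on the tether must choose between two diastereotopic alkenes to set C5. After syn insertion the palladium at C9 has no syn hydrogen on C10 and must isomerise through its enolate form before the alkene can return. The dienone needs a branched, stereodefined side chain at its quaternary carbon, which is hard to introduce by dearomatisation.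
- Comparison: the chosen plan sets C5 by suprafacial chirality transfer instead of remote group selection, and its ring closure needs no β-hydride geometry. It pays for this with a key step that has no direct precedent.

Key step: step 7

Assumption: the C7 configuration of aldol adduct 17 is left undefined because that centre is erased in step 12.

## Route

Step 1
Reactants: 1 2,3-dimethylcyclohex-2-en-1-one
Product: 2 (1R)-2,3-dimethylcyclohex-2-en-1-ol
Conditions: (3aS)-1-methyl-3,3-diphenyltetrahydro-1H,3H-pyrrolo[1,2-c][1,3,2]oxazaborole (10 mol %), BH3·SMe2, THF, −20 °C; MeOH, then H2O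
Reagents that add atoms: none
Why: Corey–Bakshi–Shibata reduction; the fully substituted alkene side is the large group and the CH2 side the small one, so the (S)-catalyst should deliver hydride to the face that gives the (R)-allylic alcohol, and 1,2-reduction outruns hydroboration of the hindered alkene.

Step 2
Reactants: 2 (1R)-2,3-dimethylcyclohex-2-en-1-ol; 3 propanoyl chloride
Product: 4 (1R)-2,3-dimethylcyclohex-2-en-1-yl propanoate
Conditions: pyridine, 4-(dimethylamino)pyridine (5 mol %), CH2Cl2, 0 °C → rt
Reagents that add atoms: none
Why: nucleophile-catalysed O-acylation of a secondary allylic alcohol; the carbinol centre is not touched.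

Step 3
Reactants: 4 (1R)-2,3-dimethylcyclohex-2-en-1-yl propanoate
Product: 7 (2R)-2-[(1R)-1,2-dimethylcyclohex-2-en-1-yl]propanoic acid, via Z-silyl ketene acetal 5 (not isolated), via trimethylsilyl ester 6 (not isolated)
Conditions: LiN(i-Pr)2, THF/DMPU, −78 °C; Me3SiCl, Et3N, −78 °C → 60 °C; 1 M HCl
Reagents that add atoms: none
Why: Ireland–Claisen rearrangement; the suprafacial [3,3] shift forms C4–C5 on the face the C–O bond leaves, so the (R)-carbinol should become (5R), and the Z-ketene acetal (enolisation in the presence of DMPU) reacting through the boat-like transition state usual for cyclohexenyl esters should place the C4 methyl to give (4R).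

Step 4
Reactants: 7 (2R)-2-[(1R)-1,2-dimethylcyclohex-2-en-1-yl]propanoic acid
Product: 8 (2R)-2-[(1R)-1,2-dimethyl-4-oxocyclohex-2-en-1-yl]propanoic acid
Conditions: Rh2(cap)4 (dirhodium tetrakis(caprolactamate), 1 mol %), t-BuOOH (70 % in water), CH2Cl2, 40 °C
Reagents that add atoms: tert-butyl hydroperoxide, CC(C)(C)OO
Why: catalytic allylic oxidation by tert-butylperoxyl radicals; C8 is the only ring methylene beside the alkene (C5 is quaternary) and is attacked in preference to the C1 methyl, as 1-methylcyclohexenes give 3-methylcyclohexenones.

Step 5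
Reactants: 8 (2R)-2-[(1R)-1,2-dimethyl-4-oxocyclohex-2-en-1-yl]propanoic acid
Product: 10 tert-butyldimethylsilyl (2R)-2-[(1R)-4-(tert-butyldimethylsilyloxy)-1-methyl-2-methylidenecyclohex-3-en-1-yl]propanoate, via dipotassium dianion 9 (not isolated)
Conditions: KOt-Bu (2.5 equiv), THF, 0 °C; t-BuMe2SiCl (3 equiv), 0 °C → rt; filtration under argon
Reagents that add atoms: tert-butyldimethylsilyl chloride, CC(C)(C)[Si](C)(C)Cl
Why: thermodynamic dienolate formation and O-silylation; under equilibrating conditions (tert-butanol as proton shuttle) the through-conjugated dienolate from the C1 methyl, the only γ-position with hydrogen, should be favoured over the cross-conjugated C7 enolate. The carboxylate is inert as an electrophile and keeps C4–H non-acidic, and any lactone formed by conjugate addition of the carboxylate reopens under the base.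

Step 6
Reactants: 10 tert-butyldimethylsilyl (2R)-2-[(1R)-4-(tert-butyldimethylsilyloxy)-1-methyl-2-methylidenecyclohex-3-en-1-yl]propanoate
Product: 11 tert-butyl({(3R)-3-[(1R)-4-(tert-butyldimethylsilyloxy)-1-methyl-2-methylidenecyclohex-3-en-1-yl]but-1-en-2-yl}oxy)dimethylsilane
Conditions: Cp2TiMe2 (3 equiv), toluene, 70 °C, dark
Reagents that add atoms: dimethyltitanocene, [CH3-].[CH3-].[Ti+4].c1cc[cH-]c1.c1cc[cH-]c1
Why: Petasis methylenation of a silyl ester, a known route to silyl enol ethers of methyl ketones; the non-basic, non-acidic titanium methylidene introduces C2 without touching C4–H or the dienol ether.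

Step 7
Reactants: 11 tert-butyl({(3R)-3-[(1R)-4-(tert-butyldimethylsilyloxy)-1-methyl-2-methylidenecyclohex-3-en-1-yl]but-1-en-2-yl}oxy)dimethylsilane
Product: 12 (1R,8aR)-1,8a-dimethyl-3,4,8,8a-tetrahydronaphthalene-2,6(1H,7H)-dione
Conditions: reticulated vitreous carbon anode, Pt cathode, undivided cell, constant current (2.2 F/mol), 0.1 M LiClO4, 2,6-lutidine, MeCN/i-PrOH (4:1), 0 °C
Reagents that add atoms: none
Why: Proposed new method: anodic removal of one electron from the more electron-rich silyl dienol ether should give a radical cation with spin and charge at C9 and C1; the pendant silyl enol ether adds through C2 to the unhindered C1 terminus, leaving a silyloxyallyl radical (C8–C9–C10) and a C3 silyloxocarbenium ion, and a second oxidation with transfer of both silyl groups to propan-2-ol gives the C3 ketone and the C9–C10 enone. The closest known reaction types are the anodic or (NH4)2Ce(NO3)6-mediated intramolecular coupling of bis(silyl enol ethers) to 1,4-diketones and the radical-cation cyclisation of 2,5-disubstituted hexa-1,5-dienes; the enol ether/dienol ether version leading to a 1,6-dione is the extension. Ring A closes by joining the two CH2 termini of a hexa-1,5-diene, a six-membered closure that is endo with respect to both alkenes and can pass through a chair-like array held by the C4–C5 bond. No stereocentre is formed, and C4 and C5 are spectators. The step needs chemoselective oxidation, which the lower oxidation potential of the dienol ether provides. It needs bonding at C1 and not C9; attack at C9 would build a bridged bicyclo[3.3.1] skeleton and give up the allylic radical. It also needs an intact C4 centre, for which 2,6-lutidine buffers the acid released at the anode.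

Step 8
Reactants: 12 (1R,8aR)-1,8a-dimethyl-3,4,8,8a-tetrahydronaphthalene-2,6(1H,7H)-dione
Product: 13 (4aR,5R,6S)-6-hydroxy-4a,5-dimethyl-4,4a,5,6,7,8-hexahydronaphthalen-2(3H)-one
Conditions: Li(s-Bu)3BH (1.05 equiv), THF, −78 °C; H2O
Reagents that add atoms: none
Why: hindered borohydride reduction; the saturated C3 ketone is more electrophilic than the β,β-disubstituted enone, and the axial C14 methyl blocks axial attack, so equatorial delivery anti to C14 should give the axial (3S) alcohol cis to both methyl groups.

Step 9
Reactants: 13 (4aR,5R,6S)-6-hydroxy-4a,5-dimethyl-4,4a,5,6,7,8-hexahydronaphthalen-2(3H)-one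
Product: 14 (4aR,5R,6S)-6-(tert-butyldimethylsilyloxy)-4a,5-dimethyl-4,4a,5,6,7,8-hexahydronaphthalen-2(3H)-one
Conditions: t-BuMe2SiOTf, 2,6-lutidine, CH2Cl2, −78 → 0 °C
Reagents that add atoms: tert-butyldimethylsilyl trifluoromethanesulfonate, CC(C)(C)[Si](C)(C)OS(=O)(=O)C(F)(F)F
Why: silylation of a hindered axial alcohol with the silyl triflate; the weak base and low temperature leave the enone un-enolised.

Step 10
Reactants: 14 (4aR,5R,6S)-6-(tert-butyldimethylsilyloxy)-4a,5-dimethyl-4,4a,5,6,7,8-hexahydronaphthalen-2(3H)-one
Product: 15 (4aR,5R,6S)-6-(tert-butyldimethylsilyloxy)-4a,5-dimethyl-4,4a,5,6-tetrahydronaphthalen-2(3H)-one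
Conditions: chloranil (tetrachloro-1,4-benzoquinone, 1.5 equiv), t-BuOH, reflux
Reagents that add atoms: none
Why: quinone dehydrogenation of an octalenone to the linear dienone, as in the conversion of steroidal 4-en-3-ones into 4,6-dien-3-ones; the heteroannular dienol loses hydride from C2, so the C1=C2 alkene forms in conjugation and C7 is left alone.

Step 11
Reactants: 15 (4aR,5R,6S)-6-(tert-butyldimethylsilyloxy)-4a,5-dimethyl-4,4a,5,6-tetrahydronaphthalen-2(3H)-one; 16 acetone
Product: 17 (4aR,5R,6S)-6-(tert-butyldimethylsilyloxy)-3-(2-hydroxypropan-2-yl)-4a,5-dimethyl-4,4a,5,6-tetrahydronaphthalen-2(3H)-one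
Conditions: LiN(i-Pr)2, THF, −78 °C; acetone; AcOH, −78 °C
Reagents that add atoms: none
Why: kinetic aldol addition; C7 is the only α-position of the C8 ketone that bears hydrogen, so the cross-conjugated lithium enolate forms there, and the cold quench prevents retro-aldol cleavage.

Step 12
Reactants: 17 (4aR,5R,6S)-6-(tert-butyldimethylsilyloxy)-3-(2-hydroxypropan-2-yl)-4a,5-dimethyl-4,4a,5,6-tetrahydronaphthalen-2(3H)-one
Product: 19 (4aR,5R,6S)-6-(tert-butyldimethylsilyloxy)-4a,5-dimethyl-3-(propan-2-ylidene)-4,4a,5,6-tetrahydronaphthalen-2(3H)-one, via tertiary mesylate 18 (not isolated)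
Conditions: MsCl, Et3N (excess), CH2Cl2, 0 °C → rt
Reagents that add atoms: none
Why: sulfonylation of the tertiary aldol hydroxyl through sulfene and E1cB elimination; loss of the acidic C7 hydrogen gives the conjugated isopropylidene in preference to the isopropenyl isomer.

Step 13
Reactants: 19 (4aR,5R,6S)-6-(tert-butyldimethylsilyloxy)-4a,5-dimethyl-3-(propan-2-ylidene)-4,4a,5,6-tetrahydronaphthalen-2(3H)-one
Product: 20 (4aR,5R,6S)-6-hydroxy-4a,5-dimethyl-3-(propan-2-ylidene)-4,4a,5,6-tetrahydronaphthalen-2(3H)-one
Conditions: HF·pyridine, pyridine, THF, 0 °C → rt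
Reagents that add atoms: none
Why: fluoride cleavage of the silyl ether under buffered, non-basic conditions that should spare the trienone and the allylic C3 centre.

Step 14
Reactants: 21 (2S)-2-methylbutan-1-ol; 22 ethyl (2E)-4-(diethoxyphosphoryl)but-2-enoate
Product: 24 ethyl (2E,4E,6S)-6-methylocta-2,4-dienoate, via (2S)-2-methylbutanal 23 (not isolated)
Conditions: 2,2,6,6-tetramethylpiperidin-1-oxyl (1 mol %), KBr, NaOCl, CH2Cl2/aq. NaHCO3, 0 °C; dried CH2Cl2 layer added to 22 and LiN(SiMe3)2, THF, −78 → 0 °C
Reagents that add atoms: none
Why: nitroxyl-catalysed hypochlorite oxidation followed by vinylogous Horner–Wadsworth–Emmons olefination; the volatile, racemisable aldehyde is used in solution and meets only the preformed stabilised phosphonate anion, which gives the E,E-dienoate.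

Step 15
Reactants: 24 ethyl (2E,4E,6S)-6-methylocta-2,4-dienoate
Product: 25 (2E,4E,6S)-6-methylocta-2,4-dienoic acid
Conditions: LiOH, THF/MeOH/H2O, rt; 1 M HCl
Reagents that add atoms: lithium hydroxide, [Li+].[OH-]
Why: saponification; the ε-stereocentre is not acidic enough to be disturbed by aqueous hydroxide.

Step 16
Reactants: 20 (4aR,5R,6S)-6-hydroxy-4a,5-dimethyl-3-(propan-2-ylidene)-4,4a,5,6-tetrahydronaphthalen-2(3H)-one; 25 (2E,4E,6S)-6-methylocta-2,4-dienoic acid
Product: 27 (1R,2S,8aR)-1,8a-dimethyl-6-oxo-7-(propan-2-ylidene)-1,2,6,7,8,8a-hexahydronaphthalen-2-yl (2E,4E,6S)-6-methylocta-2,4-dienoate, via mixed anhydride 26 (not isolated)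
Conditions: 2,4,6-Cl3C6H2COCl, Et3N, THF, rt; then 20, 4-(dimethylamino)pyridine, toluene, rt
Reagents that add atoms: none
Why: Yamaguchi esterification; the hindered mixed anhydride is attacked at the dienoyl carbonyl, which allows acylation of the crowded axial allylic alcohol without strong base and with retention at C3.

## Compound list

1 | 2,3-dimethylcyclohex-2-en-1-one | CC1=C(C)C(=O)CCC1 | starting material
2 | (1R)-2,3-dimethylcyclohex-2-en-1-ol | O[C@@H]1CCCC(C)=C1C | intermediate
3 | propanoyl chloride | CCC(=O)Cl | starting material
4 | (1R)-2,3-dimethylcyclohex-2-en-1-yl propanoate | CCC(=O)O[C@@H]1CCCC(C)=C1C | intermediate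
5 | {[(1Z)-1-{[(1R)-2,3-dimethylcyclohex-2-en-1-yl]oxy}prop-1-en-1-yl]oxy}trimethylsilane | C/C=C(\O[Si](C)(C)C)O[C@@H]1CCCC(C)=C1C | intermediate
6 | trimethylsilyl (2R)-2-[(1R)-1,2-dimethylcyclohex-2-en-1-yl]propanoate | C[Si](C)(C)OC(=O)[C@H](C)[C@@]1(C)CCCC=C1C | intermediate
7 | (2R)-2-[(1R)-1,2-dimethylcyclohex-2-en-1-yl]propanoic acid | OC(=O)[C@H](C)[C@@]1(C)CCCC=C1C | intermediate
8 | (2R)-2-[(1R)-1,2-dimethyl-4-oxocyclohex-2-en-1-yl]propanoic acid | OC(=O)[C@H](C)[C@@]1(C)CCC(=O)C=C1C | intermediate
9 | dipotassium (2R)-2-[(1R)-1-methyl-2-methylidene-4-oxidocyclohex-3-en-1-yl]propanoate | [K+].[K+].[O-]C(=O)[C@H](C)[C@@]1(C)CCC([O-])=CC1=C | intermediate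
10 | tert-butyldimethylsilyl (2R)-2-[(1R)-4-(tert-butyldimethylsilyloxy)-1-methyl-2-methylidenecyclohex-3-en-1-yl]propanoate | CC(C)(C)[Si](C)(C)OC(=O)[C@H](C)[C@@]1(C)CCC(O[Si](C)(C)C(C)(C)C)=CC1=C | intermediate
11 | tert-butyl({(3R)-3-[(1R)-4-(tert-butyldimethylsilyloxy)-1-methyl-2-methylidenecyclohex-3-en-1-yl]but-1-en-2-yl}oxy)dimethylsilane | C=C(O[Si](C)(C)C(C)(C)C)[C@H](C)[C@@]1(C)CCC(O[Si](C)(C)C(C)(C)C)=CC1=C | intermediate
12 | (1R,8aR)-1,8a-dimethyl-3,4,8,8a-tetrahydronaphthalene-2,6(1H,7H)-dione (cis-4,5-dimethyl 9-ene-3,8-dione) | C[C@H]1C(=O)CCC2=CC(=O)CC[C@]12C | intermediate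
13 | (4aR,5R,6S)-6-hydroxy-4a,5-dimethyl-4,4a,5,6,7,8-hexahydronaphthalen-2(3H)-one | O[C@H]1CCC2=CC(=O)CC[C@]2(C)[C@H]1C | intermediate
14 | (4aR,5R,6S)-6-(tert-butyldimethylsilyloxy)-4a,5-dimethyl-4,4a,5,6,7,8-hexahydronaphthalen-2(3H)-one | CC(C)(C)[Si](C)(C)O[C@H]1CCC2=CC(=O)CC[C@]2(C)[C@H]1C | intermediate
15 | (4aR,5R,6S)-6-(tert-butyldimethylsilyloxy)-4a,5-dimethyl-4,4a,5,6-tetrahydronaphthalen-2(3H)-one | CC(C)(C)[Si](C)(C)O[C@H]1C=CC2=CC(=O)CC[C@]2(C)[C@H]1C | intermediate
16 | acetone | CC(C)=O | starting material
17 | (4aR,5R,6S)-6-(tert-butyldimethylsilyloxy)-3-(2-hydroxypropan-2-yl)-4a,5-dimethyl-4,4a,5,6-tetrahydronaphthalen-2(3H)-one (either C3 epimer) | CC(C)(C)[Si](C)(C)O[C@H]1C=CC2=CC(=O)C(C(C)(C)O)C[C@]2(C)[C@H]1C | intermediate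
18 | methanesulfonate of the tertiary hydroxyl of 17 | CC(C)(C)[Si](C)(C)O[C@H]1C=CC2=CC(=O)C(C(C)(C)OS(C)(=O)=O)C[C@]2(C)[C@H]1C | intermediate
19 | (4aR,5R,6S)-6-(tert-butyldimethylsilyloxy)-4a,5-dimethyl-3-(propan-2-ylidene)-4,4a,5,6-tetrahydronaphthalen-2(3H)-one | CC(C)(C)[Si](C)(C)O[C@H]1C=CC2=CC(=O)C(=C(C)C)C[C@]2(C)[C@H]1C | intermediate
20 | (4aR,5R,6S)-6-hydroxy-4a,5-dimethyl-3-(propan-2-ylidene)-4,4a,5,6-tetrahydronaphthalen-2(3H)-one | O[C@H]1C=CC2=CC(=O)C(=C(C)C)C[C@]2(C)[C@H]1C | intermediate
21 | (2S)-2-methylbutan-1-ol | CC[C@H](C)CO | starting material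
22 | ethyl (2E)-4-(diethoxyphosphoryl)but-2-enoate | CCOC(=O)/C=C/CP(=O)(OCC)OCC | starting material
23 | (2S)-2-methylbutanal | CC[C@H](C)C=O | intermediate
24 | ethyl (2E,4E,6S)-6-methylocta-2,4-dienoate | CC[C@H](C)/C=C/C=C/C(=O)OCC | intermediate
25 | (2E,4E,6S)-6-methylocta-2,4-dienoic acid | CC[C@H](C)/C=C/C=C/C(=O)O | intermediate
26 | (2E,4E,6S)-6-methylocta-2,4-dienoic 2,4,6-trichlorobenzoic anhydride | CC[C@H](C)/C=C/C=C/C(=O)OC(=O)c1c(Cl)cc(Cl)cc1Cl | intermediate
27 | (1R,2S,8aR)-1,8a-dimethyl-6-oxo-7-(propan-2-ylidene)-1,2,6,7,8,8a-hexahydronaphthalen-2-yl (2E,4E,6S)-6-methylocta-2,4-dienoate | CC[C@H](C)/C=C/C=C/C(=O)O[C@H]1C=CC2=CC(=O)C(=C(C)C)C[C@]2(C)[C@H]1C | target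

## Step count and least certain steps

Total: 16 steps. Longest linear sequence: 14 steps (steps 1–13 and 16); steps 14 and 15 form the side branch.

**Step 7 (key step).** The radical cation may be captured by the alcohol co-solvent or lose its silyl group before the C–C bond forms, or it may bond through C9. Intramolecular trapping of a dienol ether radical cation at its remote terminus by a silyl enol ether has no direct precedent, and the closure is endo at both alkenes.

The fallback is a polar closure by known reactions. It sets out from acid 7:
- Methyllithium addition to the carboxylate gives (3R)-3-[(1R)-1,2-dimethylcyclohex-2-en-1-yl]butan-2-one F1.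
- Allylic oxidation as in step 4 gives (4R)-3,4-dimethyl-4-[(2R)-3-oxobutan-2-yl]cyclohex-2-en-1-one F2.
- Wohl–Ziegler bromination of the γ-methyl group with N-bromosuccinimide gives (4R)-3-(bromomethyl)-4-methyl-4-[(2R)-3-oxobutan-2-yl]cyclohex-2-en-1-one F3. This inverts the polarity of C1.
- The kinetic C2 enolate, formed with LiN(SiMe3)2 at low temperature, displaces the allylic bromide in a 6-exo-tet alkylation.

The sequence returns to the route at dione 12.

**Step 3.** Discrimination between boat-like and chair-like transition states may be poor. The ring carries methyl groups on both alkene carbons, so either topology meets a methyl–methyl contact, and the result would be a mixture of C4 epimers.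

The fallback sets C4 on a rigid template. It sets out from alcohol 2:
- Johnson–Claisen rearrangement with triethyl orthoacetate gives ethyl [(1R)-1,2-dimethylcyclohex-2-en-1-yl]acetate F4.
- Saponification gives [(1R)-1,2-dimethylcyclohex-2-en-1-yl]acetic acid F5.
- Iodolactonisation gives the cis-fused (3aR,7S,7aS)-7-iodo-3a,7a-dimethylhexahydro-1-benzofuran-2(3H)-one F6.
- Methylation of its lithium enolate on the convex face, cis to C14, gives (3R,3aR,7S,7aS)-7-iodo-3,3a,7a-trimethylhexahydro-1-benzofuran-2(3H)-one F7.
- Zinc in acetic acid then removes iodide and carboxylate together.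

The sequence returns to the route at acid 7.

**Step 5.** Silylation may occur through the cross-conjugated C7 enolate if proton exchange is slower than trapping, or the carboxylate may add to C10, since the exocyclic extended dienolate is only thermodynamically preferred.

The fallback generates the dienolate reductively. It sets out from enone acid 8:
- Silylation with t-BuMe2SiCl and imidazole gives tert-butyldimethylsilyl (2R)-2-[(1R)-1,2-dimethyl-4-oxocyclohex-2-en-1-yl]propanoate F8.
- Radical bromination of the C1 methyl gives tert-butyldimethylsilyl (2R)-2-[(1R)-2-(bromomethyl)-1-methyl-4-oxocyclohex-2-en-1-yl]propanoate F9.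
- Zinc dust with t-BuMe2SiCl inserts into the allylic C–Br bond, and the zinc dienolate, which can only be the extended one, is silylated on oxygen.

The sequence returns to the route at silyl ester 10.

**Step 6.** Methylenation of the crowded silyl ester may be incomplete, and silyl groups may be lost on prolonged heating, because the carbonyl is flanked by the C4 branch and a bulky silyloxy group.

The fallback moves the methylenation to a methyl ester. It sets out from enone acid 8:
- Esterification with Me3SiCHN2 gives methyl (2R)-2-[(1R)-1,2-dimethyl-4-oxocyclohex-2-en-1-yl]propanoate F10.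
- The conditions of step 5 give methyl (2R)-2-[(1R)-4-(tert-butyldimethylsilyloxy)-1-methyl-2-methylidenecyclohex-3-en-1-yl]propanoate F11.
- Petasis methylenation of the methyl ester gives tert-butyl({(4R)-4-[(2R)-3-methoxybut-3-en-2-yl]-4-methyl-3-methylidenecyclohex-1-en-1-yl}oxy)dimethylsilane F12.
- F12 is submitted to the electrolysis of step 7, followed by a mild aqueous acid wash.

The sequence returns to the route at dione 12.

## Further compounds

F1 | step 7 | (3R)-3-[(1R)-1,2-dimethylcyclohex-2-en-1-yl]butan-2-one | CC(=O)[C@H](C)[C@@]1(C)CCCC=C1C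
F2 | step 7 | (4R)-3,4-dimethyl-4-[(2R)-3-oxobutan-2-yl]cyclohex-2-en-1-one | CC(=O)[C@H](C)[C@@]1(C)CCC(=O)C=C1C
F3 | step 7 | (4R)-3-(bromomethyl)-4-methyl-4-[(2R)-3-oxobutan-2-yl]cyclohex-2-en-1-one | CC(=O)[C@H](C)[C@@]1(C)CCC(=O)C=C1CBr
F4 | step 3 | ethyl [(1R)-1,2-dimethylcyclohex-2-en-1-yl]acetate | CCOC(=O)C[C@@]1(C)CCCC=C1C
F5 | step 3 | [(1R)-1,2-dimethylcyclohex-2-en-1-yl]acetic acid | OC(=O)C[C@@]1(C)CCCC=C1C
F6 | step 3 | (3aR,7S,7aS)-7-iodo-3a,7a-dimethylhexahydro-1-benzofuran-2(3H)-one | O=C1C[C@@]2(C)CCC[C@H](I)[C@@]2(C)O1
F7 | step 3 | (3R,3aR,7S,7aS)-7-iodo-3,3a,7a-trimethylhexahydro-1-benzofuran-2(3H)-one | O=C1[C@H](C)[C@@]2(C)CCC[C@H](I)[C@@]2(C)O1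
F8 | step 5 | tert-butyldimethylsilyl (2R)-2-[(1R)-1,2-dimethyl-4-oxocyclohex-2-en-1-yl]propanoate | CC(C)(C)[Si](C)(C)OC(=O)[C@H](C)[C@@]1(C)CCC(=O)C=C1C
F9 | step 5 | tert-butyldimethylsilyl (2R)-2-[(1R)-2-(bromomethyl)-1-methyl-4-oxocyclohex-2-en-1-yl]propanoate | CC(C)(C)[Si](C)(C)OC(=O)[C@H](C)[C@@]1(C)CCC(=O)C=C1CBr
F10 | step 6 | methyl (2R)-2-[(1R)-1,2-dimethyl-4-oxocyclohex-2-en-1-yl]propanoate | COC(=O)[C@H](C)[C@@]1(C)CCC(=O)C=C1C
F11 | step 6 | methyl (2R)-2-[(1R)-4-(tert-butyldimethylsilyloxy)-1-methyl-2-methylidenecyclohex-3-en-1-yl]propanoate | COC(=O)[C@H](C)[C@@]1(C)CCC(O[Si](C)(C)C(C)(C)C)=CC1=C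
F12 | step 6 | tert-butyl({(4R)-4-[(2R)-3-methoxybut-3-en-2-yl]-4-methyl-3-methylidenecyclohex-1-en-1-yl}oxy)dimethylsilane | COC(=C)[C@H](C)[C@@]1(C)CCC(O[Si](C)(C)C(C)(C)C)=CC1=C
A1 | alternative 1 | (3S,4R)-8,8-ethylenedioxy-4-methyl bicyclic 5(10)-en-3-ol lacking C14 (eremophilane numbering) | C[C@H]1[C@@H](O)CCC2=C1CCC1(OCCO1)C2
A2 | alternative 1 | C5,C10-methano-bridged decalin ketal with the bridge cis to the C3 hydroxyl | C[C@H]1[C@@H](O)CC[C@@]23C[C@@]12CCC4(OCCO4)C3
A3 | alternative 2 | tert-butyl{[(1R,2S,8aR)-1,8a-dimethyl-1,2,6,7,8,8a-hexahydronaphthalen-2-yl]oxy}dimethylsilane | CC(C)(C)[Si](C)(C)O[C@H]1C=CC2=CCCC[C@]2(C)[C@H]1C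
A4 | alternative 3 | 4-[(2R,3R,4Z)-3-(tert-butyldimethylsilyloxy)-5-iodopent-4-en-2-yl]-4-methylcyclohexa-2,5-dien-1-one | CC(C)(C)[Si](C)(C)O[C@@H](/C=C\I)[C@H](C)C1(C)C=CC(=O)C=C1
A5 | alternative 3 | (4aR,5R,6S)-6-(tert-butyldimethylsilyloxy)-4a,5-dimethyl-5,6-dihydronaphthalen-2(4aH)-one | CC(C)(C)[Si](C)(C)O[C@H]1C=CC2=CC(=O)C=C[C@]2(C)[C@H]1C
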